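**Assumptions:** the target is read as the (R)-benzylic alcohol with an (E)-alkene in a 22-membered diaryl-ether cyclophane. Grignard reagents are made in situ from the commercial bromides and not counted as steps; catalysts are not numbered. The route is a design from known reaction classes and has not been run.

## Retrosynthetic overview

1. The (R)-carbinol comes from a late asymmetric transfer hydrogenation of a macrocyclic aryl ketone, so the stereocentre is set last.
2. The three phenols are unmasked from methyl ethers at the ketone stage, because BBr3 would ionise the benzylic alcohol.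
3. The only ring formed is the 22-membered macrocycle, closed by RCM at the C=C; both benzene rings are bought.
4. The diaryl ether comes from an Ullmann coupling of a 3-alkyl-5-methoxyphenol with a 4-bromo-3,5-dimethoxyphenyl ketone.
5. Both side chains come from alkenyl Grignard reagents (C7 onto ring A by Kumada coupling, C8 onto the ring-B aldehyde).

## Route

**Step 1**
Reactants: 1, 1-bromo-3,5-dimethoxybenzene; 2, 7-bromohept-1-ene
Product: 3, 1-(hept-6-en-1-yl)-3,5-dimethoxybenzene
Conditions: 2, Mg, THF (forms hept-6-enylmagnesium bromide in situ, 1.3 equiv); then 1, PdCl2(dppf) (3 mol%), THF, reflux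
Reagents that add atoms: none
Why: Kumada–Corriu sp2–sp3 cross-coupling, where dppf suppresses β-hydride elimination from the primary alkyl-Pd species and the methyl ethers and remote alkene are inert; every heavy atom of 3 comes from 1 and 2.

**Step 2**
Reactants: 3, 1-(hept-6-en-1-yl)-3,5-dimethoxybenzene
Product: 4, 3-(hept-6-en-1-yl)-5-methoxyphenol
Conditions: NaSEt (3–4 equiv, from EtSH/NaH), DMF, 140 °C; aq. HCl work-up
Reagents that add atoms: none
Why: SN2 O-demethylation by thiolate, which stops at the mono-phenol because the phenoxide formed deactivates the second OMe; the alkene is untouched.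

**Step 3**
Reactants: 5, 4-bromo-3,5-dimethoxybenzaldehyde; 6, 8-bromooct-1-ene
Product: 7, (±)-1-(4-bromo-3,5-dimethoxyphenyl)non-8-en-1-ol
Conditions: 6, Mg, THF (forms oct-7-enylmagnesium bromide in situ, 1.2 equiv); add to 5, THF, −40 → 0 °C; NH4Cl
Reagents that add atoms: none
Why: Grignard 1,2-addition to a non-enolisable aryl aldehyde, far faster at ≤0 °C than Br/Mg exchange at the hindered aryl bromide; the racemic centre is erased in step 4.

**Step 4**
Reactants: 7, (±)-1-(4-bromo-3,5-dimethoxyphenyl)non-8-en-1-ol
Product: 8, 1-(4-bromo-3,5-dimethoxyphenyl)non-8-en-1-one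
Conditions: Dess–Martin periodinane, NaHCO3, CH2Cl2, rt
Reagents that add atoms: none
Why: Dess–Martin oxidation of a secondary benzylic alcohol to the aryl ketone under buffered neutral conditions that leave the aryl bromide and terminal alkene alone.

**Step 5**
Reactants: 4, 3-(hept-6-en-1-yl)-5-methoxyphenol (1.2 equiv); 8, 1-(4-bromo-3,5-dimethoxyphenyl)non-8-en-1-one
Product: 9, 1-{4-[3-(hept-6-en-1-yl)-5-methoxyphenoxy]-3,5-dimethoxyphenyl}non-8-en-1-one
Conditions: CuI (10 mol%), picolinic acid (20 mol%), K3PO4, DMSO, 90–100 °C
Reagents that add atoms: none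
Why: Ligand-accelerated Ullmann diaryl ether coupling, helped by the para-acyl group activating the C–Br bond and by the unhindered phenol; the ketone and alkenes tolerate K3PO4/DMSO.

**Step 6**
Reactants: 9, the acyclic diene ketone
Product: 10, (E)-macrocyclic tri-O-methyl ketone (22-membered ring)
Conditions: Grubbs II (5–10 mol%), CH2Cl2 (1 mM), 40 °C, Ar sparge; Z-isomer removed on AgNO3–SiO2
Reagents that add atoms: none
Why: Ring-closing metathesis of two unhindered terminal olefins at high dilution with loss of ethylene, where secondary metathesis equilibrates the unstrained 22-membered ring toward the more stable E-alkene (expected E-major, roughly 4–8:1).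

**Step 7**
Reactants: 10, (E)-macrocyclic tri-O-methyl ketone
Product: 11, (E)-macrocyclic triphenol ketone
Conditions: BBr3 (6–8 equiv), CH2Cl2, −78 → 0 °C; MeOH then aq. NaHCO3 at low temperature
Reagents that add atoms: none
Why: BBr3 cleavage of the three aryl methyl ethers at the ketone oxidation level, where there is no ionisable benzylic C–O bond; the diaryl ether and aryl ketone are stable and the isolated disubstituted alkene survives at low temperature with a basic quench.

**Step 8**
Reactants: 11, (E)-macrocyclic triphenol ketone
Product: 12, target, (R)-alcohol, (E)-alkene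
Conditions: RuCl(p-cymene)[(R,R)-TsDPEN] (3–5 mol%), HCO2H/Et3N (5:2), DMF, 25–40 °C
Reagents that add atoms: none
Why: Noyori asymmetric transfer hydrogenation, where the (R,R)-catalyst gives the (R)-aryl alkyl carbinol (same sense as acetophenone to (R)-1-phenylethanol), reduces C=O but not the isolated C=C, and should tolerate the phenols, which are meta to the ketone; the stereocentre is made last, so nothing can scramble it.

## Compound list

1 | 1-bromo-3,5-dimethoxybenzene | COc1cc(Br)cc(OC)c1 | starting material
2 | 7-bromohept-1-ene | C=CCCCCCBr | starting material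
3 | 1-(hept-6-en-1-yl)-3,5-dimethoxybenzene | COc1cc(CCCCCC=C)cc(OC)c1 | intermediate
4 | 3-(hept-6-en-1-yl)-5-methoxyphenol | COc1cc(O)cc(CCCCCC=C)c1 | intermediate
5 | 4-bromo-3,5-dimethoxybenzaldehyde | COc1cc(C=O)cc(OC)c1Br | starting material
6 | 8-bromooct-1-ene | C=CCCCCCCBr | starting material
7 | (±)-1-(4-bromo-3,5-dimethoxyphenyl)non-8-en-1-ol | COc1cc(C(O)CCCCCCC=C)cc(OC)c1Br | intermediate
8 | 1-(4-bromo-3,5-dimethoxyphenyl)non-8-en-1-one | COc1cc(C(=O)CCCCCCC=C)cc(OC)c1Br | intermediate
9 | 1-{4-[3-(hept-6-en-1-yl)-5-methoxyphenoxy]-3,5-dimethoxyphenyl}non-8-en-1-one | COc1cc(CCCCCC=C)cc(Oc2c(OC)cc(cc2OC)C(=O)CCCCCCC=C)c1 | intermediate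
10 | (E)-macrocyclic tri-O-methyl ketone (22-membered diaryl-ether cyclophane) | COc1cc2cc(c1)Oc1c(OC)cc(cc1OC)C(=O)CCCCCC/C=C/CCCCC2 | intermediate
11 | (E)-macrocyclic triphenol ketone | Oc1cc2cc(c1)Oc1c(O)cc(cc1O)C(=O)CCCCCC/C=C/CCCCC2 | intermediate
12 | target, (R)-carbinol, (E)-alkene | Oc1cc2cc(c1)Oc1c(O)cc(cc1O)[C@H](O)CCCCCC/C=C/CCCCC2 | target

## Summary

Total steps: 8. Longest linear sequence: 6 (steps 1, 2, 5, 6, 7, 8).

Three steps most likely to fail:

1. **Step 6 (RCM).** The risk is an E/Z mixture and cyclic dimers. Fallback: build the chains from 8-bromooct-2-yne and 9-bromonon-2-yne, close the ring by alkyne metathesis with a Mo alkylidyne catalyst, then convert the cycloalkyne to the E-alkene by Ru-catalysed trans-hydrosilylation ([Cp*Ru(MeCN)3]PF6, (EtO)3SiH) and protodesilylation (AgF). This fixes the E geometry by mechanism.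

2. **Step 5 (Ullmann coupling).** The bromide is flanked by two methoxy groups and may couple poorly. Fallback: invert the polarity. Use 1-(4-hydroxy-3,5-dimethoxyphenyl)non-8-en-1-one (from syringaldehyde) as the nucleophile and arylate it with a ring-A aryl(mesityl)iodonium salt (t-BuOK, THF, rt). This metal-free arylation suits 2,6-disubstituted phenols.

3. **Step 8 (asymmetric reduction of the unprotected triphenol).** Conversion or ee may be poor on the free phenols. Fallback: silylate 11 to the tris-TBS ether, reduce with (S)-Me-CBS/BH3·SMe2 (gives R), and remove the silyl groups with TBAF. Fluoride conditions cannot ionise the benzylic alcohol. The same detour also covers step 7 if BBr3 damages the macrocyclic alkene, by demethylating and silylating before RCM.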